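**Retrosynthetic overview**
1. The target comes from a double O-debenzylation of a diaryl ether phenol, which comes from dehydrogenative aromatisation of a 3-aryloxy-cyclohexenone (ring B stays a cyclohexane-1,3-dione until the ether bond exists).
2. The ether C–O bond is made by addition–elimination of the ring A salicylate phenoxide on the β-chloro enone of benzyl 4-methyl-2,6-dioxocyclohexanecarboxylate.
3. The ring B carbons are closed by a Dieckmann reaction of dibenzyl 5-methyl-3-oxoheptanedioate; its key C–C bond comes from an intermolecular decarboxylative Claisen (Masamune) condensation of monobenzyl 3-methylglutarate with monobenzyl malonate.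
4. Ring A is a purchased benzene (2-chlororesorcinol) elaborated by Vilsmeier formylation, selective 4-O-benzylation and 2-O-methylation, Baeyer–Villiger (CHO to OH), magnesium-directed ortho-formylation and oxidation to the methyl ester.
5. Ring order: ring A is aromatic from the start; ring B is closed as a carbocycle (Claisen, then Dieckmann), joined to ring A, and aromatised last.

Assumption: the target SMILES carries no stereodescriptor and the molecule has no stereocentre or stable stereoaxis, so it is one achiral compound; the racemic intermediates lose their stereocentre when ring B is aromatised.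

**Route**

Step 1
Reactants: 1 2-chlororesorcinol (2-chlorobenzene-1,3-diol)
Product: 3 3-chloro-2,4-dihydroxybenzaldehyde, via iminium chloride 2 (not isolated)
Conditions: POCl3, DMF, MeCN, 0 °C → rt; then H2O, 50 °C
Reagents that add atoms: N,N-dimethylformamide CN(C)C=O; water O
Why: Vilsmeier–Haack formylation, in which the chloroiminium ion can only attack C4/C6 (equivalent by symmetry, each para to one OH and ortho to the other), so a single aldehyde forms after hydrolysis and no stereocentre is created.

Step 2
Reactants: 3 3-chloro-2,4-dihydroxybenzaldehyde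
Product: 4 4-(benzyloxy)-3-chloro-2-hydroxybenzaldehyde
Conditions: BnBr (1.05 equiv), NaHCO3, MeCN, 80 °C
Reagents that add atoms: benzyl bromide BrCc1ccccc1
Why: Williamson ether synthesis made regioselective by acidity, since the weak base ionises only the 4-OH (para to CHO) while the 2-OH stays locked in a hydrogen bond to the aldehyde; no stereocentre is formed.

Step 3
Reactants: 4 4-(benzyloxy)-3-chloro-2-hydroxybenzaldehyde
Product: 5 4-(benzyloxy)-3-chloro-2-methoxybenzaldehyde
Conditions: MeI, K2CO3, DMF, 40 °C
Reagents that add atoms: iodomethane CI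
Why: Williamson O-methylation of the remaining chelated phenol under a stronger base in a dipolar solvent fixes the methyl ether that becomes the OMe of ring A; no stereocentre is formed.

Step 4
Reactants: 5 4-(benzyloxy)-3-chloro-2-methoxybenzaldehyde
Product: 7 4-(benzyloxy)-3-chloro-2-methoxyphenol, via aryl formate 6 (not isolated)
Conditions: mCPBA, CH2Cl2, 0 °C → rt; aq. NaHCO3 wash; then K2CO3 (cat.), MeOH, rt
Reagents that add atoms: mCPBA O=C(OO)c1cccc(Cl)c1
Why: Baeyer–Villiger (Dakin-type) oxidation, in which the electron-rich aryl group (ortho-OMe, para-OBn) migrates in preference to hydride to give the aryl formate, which base-catalysed methanolysis converts into the phenol; no stereocentre is formed.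

Step 5
Reactants: 7 4-(benzyloxy)-3-chloro-2-methoxyphenol
Product: 9 5-(benzyloxy)-4-chloro-2-hydroxy-3-methoxybenzaldehyde, via hydroxymethylphenol 8 (not isolated)
Conditions: MgCl2, Et3N, (CH2O)n, MeCN, reflux; 1 M HCl work-up
Reagents that add atoms: paraformaldehyde (reacts as formaldehyde) C=O
Why: Casnati–Skattebøl ortho-formylation, in which formaldehyde is delivered inside the magnesium phenoxide to the only free ortho carbon (the other ortho carbon bears OMe and the para carbon bears OBn) and a second formaldehyde oxidises the benzylic alkoxide by Oppenauer-type hydride transfer; no stereocentre is formed.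

Step 6
Reactants: 9 5-(benzyloxy)-4-chloro-2-hydroxy-3-methoxybenzaldehyde
Product: 10 5-(benzyloxy)-4-chloro-2-hydroxy-3-methoxybenzoic acid
Conditions: NaClO2, NaH2PO4, 2-methyl-2-butene, t-BuOH/H2O, rt
Reagents that add atoms: NaClO2 [Na+].[O-]Cl=O
Why: Pinnick (Lindgren) oxidation, in which chlorous acid oxidises only the aldehyde and the alkene scavenger removes HOCl before it can chlorinate the phenol ring; no stereocentre is formed.

Step 7
Reactants: 10 5-(benzyloxy)-4-chloro-2-hydroxy-3-methoxybenzoic acid
Product: 11 methyl 5-(benzyloxy)-4-chloro-2-hydroxy-3-methoxybenzoate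
Conditions: MeI, KHCO3, DMF, rt
Reagents that add atoms: iodomethane CI
Why: SN2 O-alkylation of the carboxylate, where KHCO3 ionises only the acid so the hydrogen-bonded salicylate OH needed for the ether bond stays free; no stereocentre is formed.

Step 8
Reactants: 12 3-methylglutaric anhydride
Product: 13 5-(benzyloxy)-3-methyl-5-oxopentanoic acid (racemic)
Conditions: BnOH, DMAP (cat.), Et3N, CH2Cl2, rt; 1 M HCl work-up
Reagents that add atoms: benzyl alcohol OCc1ccccc1
Why: DMAP-catalysed alcoholysis of a cyclic anhydride whose two carbonyls are enantiotopic, so one constitution results and the C3 stereocentre forms as a racemate that is erased when ring B is aromatised.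

Step 9
Reactants: 13 5-(benzyloxy)-3-methyl-5-oxopentanoic acid (racemic); 14 monobenzyl malonate (3-(benzyloxy)-3-oxopropanoic acid)
Product: 17 dibenzyl 5-methyl-3-oxoheptanedioate (racemic), via acyl imidazolide 15 (not isolated), via acylmalonic acid 16 (not isolated)
Conditions: 13, CDI, THF, rt; then 14, MgCl2, Et3N, THF, rt → 45 °C; 1 M HCl work-up
Reagents that add atoms: none
Why: Masamune–Claisen (decarboxylative Claisen) condensation, in which the magnesium enolate of the malonate half-ester C-acylates the acyl imidazolide and loss of CO2 makes this intermolecular C–C bond formation irreversible and free of self-condensation; the existing racemic stereocentre is untouched.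

Step 10
Reactants: 17 dibenzyl 5-methyl-3-oxoheptanedioate (racemic)
Product: 18 benzyl 4-methyl-2,6-dioxocyclohexane-1-carboxylate (enolised)
Conditions: KOtBu (2.2 equiv), THF, 0 °C → 40 °C; 1 M HCl work-up
Reagents that add atoms: none
Why: Dieckmann (intramolecular Claisen) condensation, in which the doubly activated C2 carbanion attacks the remote benzyl ester in a 6-exo closure driven by formation of the very acidic 2-acyl-1,3-dione enolate; the product has a mirror plane through C1 and C4, so no configurationally stable stereocentre remains.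

Step 11
Reactants: 18 benzyl 4-methyl-2,6-dioxocyclohexane-1-carboxylate
Product: 19 benzyl 2-chloro-4-methyl-6-oxocyclohex-1-ene-1-carboxylate (racemic)
Conditions: (COCl)2, DMF (cat.), CH2Cl2, 0 °C → rt; used crude
Reagents that add atoms: oxalyl chloride ClC(=O)C(=O)Cl
Why: Vilsmeier-type conversion of the vinylogous acid (enol) into the vinylogous acid chloride, in which either enantiotopic carbonyl may react so C4 becomes a stereocentre as a racemate that step 13 erases.

Step 12
Reactants: 11 methyl 5-(benzyloxy)-4-chloro-2-hydroxy-3-methoxybenzoate; 19 benzyl 2-chloro-4-methyl-6-oxocyclohex-1-ene-1-carboxylate (racemic)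
Product: 20 benzyl 2-[4-(benzyloxy)-3-chloro-2-methoxy-6-(methoxycarbonyl)phenoxy]-4-methyl-6-oxocyclohex-1-ene-1-carboxylate (racemic)
Conditions: Cs2CO3, MeCN, 0 °C → rt
Reagents that add atoms: none
Why: Addition–elimination (vinylogous nucleophilic acyl substitution), in which the phenoxide adds to the β-carbon of the doubly activated chloro-enone and chloride leaves, a process far less sensitive to the two ortho substituents of the phenol than an aryl–aryl ether coupling; C4 stays racemic.

Step 13
Reactants: 20 benzyl 2-[4-(benzyloxy)-3-chloro-2-methoxy-6-(methoxycarbonyl)phenoxy]-4-methyl-6-oxocyclohex-1-ene-1-carboxylate (racemic)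
Product: 23 benzyl 2-[4-(benzyloxy)-3-chloro-2-methoxy-6-(methoxycarbonyl)phenoxy]-6-hydroxy-4-methylbenzoate, via silyl dienol ether 21 (not isolated), via cyclohexadienone 22 (not isolated)
Conditions: LiN(iPr)2, TMSCl, THF, −78 °C; then Pd(OAc)2 (1.1 equiv), MeCN, rt
Reagents that add atoms: none
Why: Saegusa–Ito oxidation, in which kinetic α'-enolisation and silylation are followed by palladation with divalent palladium and β-hydride elimination to a cross-conjugated dienone that is the keto tautomer of the phenol and aromatises at once, destroying the C4 stereocentre.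

Step 14
Reactants: 23 benzyl 2-[4-(benzyloxy)-3-chloro-2-methoxy-6-(methoxycarbonyl)phenoxy]-6-hydroxy-4-methylbenzoate
Product: 24 2-[3-chloro-4-hydroxy-2-methoxy-6-(methoxycarbonyl)phenoxy]-6-hydroxy-4-methylbenzoic acid (target)
Conditions: BCl3, C6HMe5, CH2Cl2, −78 °C → 0 °C; MeOH then H2O
Reagents that add atoms: none
Why: Lewis-acid O-debenzylation with pentamethylbenzene as benzyl-cation scavenger cleaves the benzyl ether and the benzyl ester without reducing the aryl chloride and without touching the methyl ester, the methyl ether or the diaryl ether; the target has no stereocentre.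

**Compound list**
1 | 2-chlororesorcinol | Oc1cccc(O)c1Cl | starting material
2 | N-[(3-chloro-2,4-dihydroxyphenyl)methylidene]-N-methylmethanaminium chloride | C[N+](C)=Cc1ccc(O)c(Cl)c1O.[Cl-] | intermediate (not isolated)
3 | 3-chloro-2,4-dihydroxybenzaldehyde | O=Cc1ccc(O)c(Cl)c1O | intermediate
4 | 4-(benzyloxy)-3-chloro-2-hydroxybenzaldehyde | O=Cc1ccc(OCc2ccccc2)c(Cl)c1O | intermediate
5 | 4-(benzyloxy)-3-chloro-2-methoxybenzaldehyde | O=Cc1ccc(OCc2ccccc2)c(Cl)c1OC | intermediate
6 | 4-(benzyloxy)-3-chloro-2-methoxyphenyl formate | O=COc1ccc(OCc2ccccc2)c(Cl)c1OC | intermediate (not isolated)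
7 | 4-(benzyloxy)-3-chloro-2-methoxyphenol | Oc1ccc(OCc2ccccc2)c(Cl)c1OC | intermediate
8 | 4-(benzyloxy)-3-chloro-6-(hydroxymethyl)-2-methoxyphenol (magnesium salt in the flask) | OCc1cc(OCc2ccccc2)c(Cl)c(OC)c1O | intermediate (not isolated)
9 | 5-(benzyloxy)-4-chloro-2-hydroxy-3-methoxybenzaldehyde | O=Cc1cc(OCc2ccccc2)c(Cl)c(OC)c1O | intermediate
10 | 5-(benzyloxy)-4-chloro-2-hydroxy-3-methoxybenzoic acid | OC(=O)c1cc(OCc2ccccc2)c(Cl)c(OC)c1O | intermediate
11 | methyl 5-(benzyloxy)-4-chloro-2-hydroxy-3-methoxybenzoate | COC(=O)c1cc(OCc2ccccc2)c(Cl)c(OC)c1O | intermediate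
12 | 3-methylglutaric anhydride | CC1CC(=O)OC(=O)C1 | starting material
13 | 5-(benzyloxy)-3-methyl-5-oxopentanoic acid (racemic) | CC(CC(=O)O)CC(=O)OCc1ccccc1 | intermediate
14 | monobenzyl malonate (3-(benzyloxy)-3-oxopropanoic acid) | OC(=O)CC(=O)OCc1ccccc1 | starting material
15 | benzyl 5-(1H-imidazol-1-yl)-3-methyl-5-oxopentanoate (racemic) | CC(CC(=O)n1ccnc1)CC(=O)OCc1ccccc1 | intermediate (not isolated)
16 | 2-[(benzyloxy)carbonyl]-7-(benzyloxy)-5-methyl-3,7-dioxoheptanoic acid (racemic, diastereomer mixture) | OC(=O)C(C(=O)OCc1ccccc1)C(=O)CC(C)CC(=O)OCc1ccccc1 | intermediate (not isolated)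
17 | dibenzyl 5-methyl-3-oxoheptanedioate (racemic) | O=C(CC(=O)CC(C)CC(=O)OCc1ccccc1)OCc1ccccc1 | intermediate
18 | benzyl 4-methyl-2,6-dioxocyclohexane-1-carboxylate (drawn as the triketo tautomer; largely enolised) | CC1CC(=O)C(C(=O)OCc2ccccc2)C(=O)C1 | intermediate
19 | benzyl 2-chloro-4-methyl-6-oxocyclohex-1-ene-1-carboxylate (racemic) | CC1CC(Cl)=C(C(=O)OCc2ccccc2)C(=O)C1 | intermediate
20 | benzyl 2-[4-(benzyloxy)-3-chloro-2-methoxy-6-(methoxycarbonyl)phenoxy]-4-methyl-6-oxocyclohex-1-ene-1-carboxylate (racemic) | COC(=O)c1cc(OCc2ccccc2)c(Cl)c(OC)c1OC1=C(C(=O)OCc2ccccc2)C(=O)CC(C)C1 | intermediate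
21 | benzyl 2-[4-(benzyloxy)-3-chloro-2-methoxy-6-(methoxycarbonyl)phenoxy]-4-methyl-6-[(trimethylsilyl)oxy]cyclohexa-1,5-diene-1-carboxylate (racemic) | COC(=O)c1cc(OCc2ccccc2)c(Cl)c(OC)c1OC1=C(C(=O)OCc2ccccc2)C(O[Si](C)(C)C)=CC(C)C1 | intermediate (not isolated)
22 | benzyl 2-[4-(benzyloxy)-3-chloro-2-methoxy-6-(methoxycarbonyl)phenoxy]-4-methyl-6-oxocyclohexa-1,4-diene-1-carboxylate | COC(=O)c1cc(OCc2ccccc2)c(Cl)c(OC)c1OC1=C(C(=O)OCc2ccccc2)C(=O)C=C(C)C1 | intermediate (not isolated)
23 | benzyl 2-[4-(benzyloxy)-3-chloro-2-methoxy-6-(methoxycarbonyl)phenoxy]-6-hydroxy-4-methylbenzoate | COC(=O)c1cc(OCc2ccccc2)c(Cl)c(OC)c1Oc1cc(C)cc(O)c1C(=O)OCc1ccccc1 | intermediate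
24 | 2-[3-chloro-4-hydroxy-2-methoxy-6-(methoxycarbonyl)phenoxy]-6-hydroxy-4-methylbenzoic acid | COC(=O)c1cc(O)c(Cl)c(OC)c1Oc1cc(C)cc(O)c1C(=O)O | target

**Summary**
Total step count: 14. Longest linear sequence: 10 steps (1 to 24 through steps 1–7 and 12–14); the ring B branch (steps 8–11) is 4 steps.

**Steps most likely to fail, with fallbacks**

Step 10 (Dieckmann closure of 17). The stabilised β-keto ester enolate is a weak nucleophile and may close slowly or reopen. The fallback closes the ring on an activated acid instead of an ester; it sets out from 12 and comes back at 18. Anhydride 12 is opened by the lithium enolate of benzyl acetate (LiN(iPr)2, 2.2 equiv, THF, −78 °C, a Claisen-type acylation) to give 7-(benzyloxy)-3-methyl-5,7-dioxoheptanoic acid F1. CDI converts its carboxyl group into the acyl imidazolide benzyl 7-(1H-imidazol-1-yl)-5-methyl-3,7-dioxoheptanoate F2. MgCl2/Et3N then brings about intramolecular C-acylation of the chelated β-keto ester enolate, which gives 18.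

Step 12 (ether formation). Chloride 19 may hydrolyse, or the hindered, hydrogen-bonded phenoxide of 11 may add poorly. The fallback makes the C–O bond on an already aromatic ring B by copper catalysis; it sets out from 18 and comes back at 24. Ph3PBr2/Et3N (CH2Cl2) gives benzyl 2-bromo-4-methyl-6-oxocyclohex-1-ene-1-carboxylate F3. DDQ (dioxane, reflux) dehydrogenates it to benzyl 2-bromo-6-hydroxy-4-methylbenzoate F4. BnBr/K2CO3 (DMF) gives benzyl 2-(benzyloxy)-6-bromo-4-methylbenzoate F5. Ullmann coupling with 11 (CuI, picolinic acid, K3PO4, DMSO, 90 °C; the ortho ester assists the copper step) gives benzyl 2-(benzyloxy)-6-[4-(benzyloxy)-3-chloro-2-methoxy-6-(methoxycarbonyl)phenoxy]-4-methylbenzoate F6. Its three benzyl groups are removed with BCl3/C6HMe5 as in step 14 to give 24.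

Step 13 (aromatisation of 20). Silylation or the palladium step may fail on this crowded substrate. The fallback dehydrogenates by selenoxide elimination; it sets out from 20 and comes back at 23. The lithium enolate of 20 (LiN(iPr)2, THF, −78 °C) is trapped with PhSeBr to give benzyl 2-[4-(benzyloxy)-3-chloro-2-methoxy-6-(methoxycarbonyl)phenoxy]-4-methyl-6-oxo-5-(phenylselanyl)cyclohex-1-ene-1-carboxylate F7. H2O2 (pyridine, CH2Cl2, 0 °C) oxidises it to benzyl 2-[4-(benzyloxy)-3-chloro-2-methoxy-6-(methoxycarbonyl)phenoxy]-4-methyl-6-oxo-5-(phenylseleninyl)cyclohex-1-ene-1-carboxylate F8. Syn-elimination of F8 at or below rt gives dienone 22, which tautomerises to 23.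

**Further compounds**
F1 | step 10 | 7-(benzyloxy)-3-methyl-5,7-dioxoheptanoic acid (racemic) | OC(=O)CC(C)CC(=O)CC(=O)OCc1ccccc1
F2 | step 10 | benzyl 7-(1H-imidazol-1-yl)-5-methyl-3,7-dioxoheptanoate (racemic) | O=C(CC(C)CC(=O)CC(=O)OCc1ccccc1)n1ccnc1
F3 | step 12 | benzyl 2-bromo-4-methyl-6-oxocyclohex-1-ene-1-carboxylate (racemic) | CC1CC(Br)=C(C(=O)OCc2ccccc2)C(=O)C1
F4 | step 12 | benzyl 2-bromo-6-hydroxy-4-methylbenzoate | Cc1cc(O)c(C(=O)OCc2ccccc2)c(Br)c1
F5 | step 12 | benzyl 2-(benzyloxy)-6-bromo-4-methylbenzoate | Cc1cc(OCc2ccccc2)c(C(=O)OCc2ccccc2)c(Br)c1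
F6 | step 12 | benzyl 2-(benzyloxy)-6-[4-(benzyloxy)-3-chloro-2-methoxy-6-(methoxycarbonyl)phenoxy]-4-methylbenzoate | COC(=O)c1cc(OCc2ccccc2)c(Cl)c(OC)c1Oc1cc(C)cc(OCc2ccccc2)c1C(=O)OCc1ccccc1
F7 | step 13 | benzyl 2-[4-(benzyloxy)-3-chloro-2-methoxy-6-(methoxycarbonyl)phenoxy]-4-methyl-6-oxo-5-(phenylselanyl)cyclohex-1-ene-1-carboxylate (racemic, diastereomer mixture) | COC(=O)c1cc(OCc2ccccc2)c(Cl)c(OC)c1OC1=C(C(=O)OCc2ccccc2)C(=O)C([Se]c2ccccc2)C(C)C1
F8 | step 13 | benzyl 2-[4-(benzyloxy)-3-chloro-2-methoxy-6-(methoxycarbonyl)phenoxy]-4-methyl-6-oxo-5-(phenylseleninyl)cyclohex-1-ene-1-carboxylate (diastereomer mixture) | COC(=O)c1cc(OCc2ccccc2)c(Cl)c(OC)c1OC1=C(C(=O)OCc2ccccc2)C(=O)C([Se](=O)c2ccccc2)C(C)C1
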